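Atom labels, used throughout: ring C1 (CMe2), C2 (CHBr), C3 (alkylidene carbon), C4 (CHCl), C5 (CH2), C6 (CHCl); side chain C7 (=CH), C8 (CH2Br). The plan exploits that the bromides at C2 and C8 stand cis on the exocyclic C3=C7 alkene of the cyclohexane ring, so both can descend from one O–O bridge. Singlet oxygen adds across C2 and C8 of a vinylcyclohexene (diene C2=C3–C7=C8). This single [4+2] event closes a 3,6-dihydro-1,2-dioxine ring, moves the alkene to C3=C7 with locked geometry and sets C2. The precursor carries C6–Cl and a cis C4–OTBS group on one ring face. C2–O and C4–O are later exchanged for halide with inversion.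

Key step: step 12

Assumption: the (2S,5S) antipode of 2,5-diphenylpyrrolidine is taken to deliver the (R)-chloride 3. If the sense of induction is the reverse, the (2R,5R) antipode is used and nothing else changes.

Step 1
Reactants: 1 methyl 3,3-dimethylpent-4-enoate
Product: 2 3,3-dimethylpent-4-enal
Conditions: i-Bu2AlH (1.05 equiv), CH2Cl2, −78 °C; aqueous quench, careful concentration (volatile)
Reagents that add atoms: none
Why: Partial reduction of an ester by i-Bu2AlH at −78 °C stops at the aldehyde level because the first hydride adduct does not collapse before the aqueous quench, and the isolated alkene is inert at this temperature.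

Step 2
Reactants: 2 3,3-dimethylpent-4-enal
Product: 4 (2R)-2-chloro-3,3-dimethylpent-4-en-1-ol, via (2R)-2-chloro-3,3-dimethylpent-4-enal 3 (not isolated)
Conditions: N-chlorosuccinimide (1.3 equiv), (2S,5S)-2,5-diphenylpyrrolidine (10 mol %), CH2Cl2, 0 °C → rt; then MeOH, NaBH4, 0 °C
Reagents that add atoms: N-chlorosuccinimide, O=C1CCC(=O)N1Cl
Why: Enamine-catalysed asymmetric α-chlorination of aldehydes accepts a tert-alkyl group on the reacting carbon, the twofold-symmetric amine decides which enamine face meets the chlorine donor and thereby sets C6, and borohydride reduction in the same flask removes the configurationally labile aldehyde at once.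

Step 3
Reactants: 4 (2R)-2-chloro-3,3-dimethylpent-4-en-1-ol
Product: 5 (2R)-2-chloro-3,3-dimethylpent-4-en-1-yl trifluoromethanesulfonate
Conditions: Tf2O (1.1 equiv), 2,6-lutidine (1.3 equiv), CH2Cl2, −78 °C; cold work-up, used at once
Reagents that add atoms: trifluoromethanesulfonic anhydride, O=S(=O)(OS(=O)(=O)C(F)(F)F)C(F)(F)F
Why: Sulfonylation of a primary alcohol with Tf2O and a hindered pyridine base leaves C6 untouched, and the neighbouring chloride slows ionisation by induction so that the triflate can be handled cold.

Step 4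
Reactants: 5 (2R)-2-chloro-3,3-dimethylpent-4-en-1-yl trifluoromethanesulfonate; 6 vinylmagnesium bromide
Product: 7 (4S)-4-chloro-3,3-dimethylhepta-1,6-diene
Conditions: CH2=CHMgBr (3 equiv), CuI (1.5 equiv), THF–Et2O, −40 °C; then 5, −78 → −20 °C
Reagents that add atoms: vinylmagnesium bromide (6), C=C[Mg]Br
Why: A Gilman-type vinyl cuprate displaces a primary alkyl triflate by SN2 substitution well below 0 °C, whereas the secondary chloride next to the quaternary carbon is far too hindered to react, so C6 keeps its configuration.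

Step 5
Reactants: 7 (4S)-4-chloro-3,3-dimethylhepta-1,6-diene
Product: 8 (4S)-4-chloro-3,3-dimethylcyclopent-1-ene
Conditions: second-generation Grubbs catalyst (H2IMes)(PCy3)Cl2Ru=CHPh (2 mol %), CH2Cl2 (0.05 M), 40 °C; silica plug, cold concentration
Reagents that add atoms: none
Why: Ring-closing metathesis starts at the unhindered allyl terminus and closes onto the neopentyl vinyl group, helped by the Thorpe–Ingold effect of the gem-dimethyl group and by loss of ethene.

Step 6
Reactants: 8 (4S)-4-chloro-3,3-dimethylcyclopent-1-ene; 9 bromoform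
Product: 10 (3S)-6,6-dibromo-3-chloro-2,2-dimethylbicyclo[3.1.0]hexane (CBr2 bridge anti to C–Cl)
Conditions: CHBr3 (3 equiv), 50% aq. NaOH, BnEt3NCl (5 mol %), CH2Cl2, 0 °C → rt; kept below rt
Reagents that add atoms: bromoform (9), BrC(Br)Br
Why: Dibromocarbene generated under phase-transfer catalysis adds to the cis-alkene in a stereospecific cheletropic [2+1] cycloaddition, mainly on the face away from C6–Cl, and the facial outcome is of no consequence because both adducts open to the same allyl cation in step 7.

Step 7
Reactants: 10 (3S)-6,6-dibromo-3-chloro-2,2-dimethylbicyclo[3.1.0]hexane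
Product: 11 (5S)-2-bromo-5-chloro-4,4-dimethylcyclohex-2-en-1-ol (both carbinol epimers)
Conditions: AgNO3 (1.5 equiv), acetone–H2O (4:1), rt, dark
Reagents that add atoms: water, O
Why: Silver-assisted loss of the endo bromide triggers the disrotatory electrocyclic opening of the cyclopropane (Woodward–Hoffmann–DePuy rule) to the 2-bromocyclohexenyl cation, which water captures at C4, the terminus remote from quaternary C1, and the C4 configuration is left open here because step 8 erases it.

Step 8
Reactants: 11 (5S)-2-bromo-5-chloro-4,4-dimethylcyclohex-2-en-1-ol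
Product: 12 (5S)-2-bromo-5-chloro-4,4-dimethylcyclohex-2-en-1-one
Conditions: Dess–Martin periodinane (1.2 equiv), CH2Cl2, 0 °C → rt
Reagents that add atoms: none
Why: Dess–Martin oxidation runs without base, so the β-chloride at C6 is not lost by E1cB elimination, and both C4 epimers merge into one enone.

Step 9
Reactants: 12 (5S)-2-bromo-5-chloro-4,4-dimethylcyclohex-2-en-1-one
Product: 13 (1R,5S)-2-bromo-5-chloro-4,4-dimethylcyclohex-2-en-1-ol
Conditions: NaBH4, CeCl3·7H2O, MeOH, −78 °C
Reagents that add atoms: none
Why: In this Luche 1,2-reduction hydride should reach the carbonyl from the face anti to C6–Cl in either ring conformer, as in the reduction of 5-substituted cyclohexenones such as carvone to the cis alcohols, which sets C4 (R) cis to C6–Cl in a weakly acidic medium that spares the β-chloride.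

Step 10
Reactants: 13 (1R,5S)-2-bromo-5-chloro-4,4-dimethylcyclohex-2-en-1-ol
Product: 14 tert-butyl{[(1R,5S)-2-bromo-5-chloro-4,4-dimethylcyclohex-2-en-1-yl]oxy}dimethylsilane
Conditions: TBSOTf (1.2 equiv), 2,6-lutidine (1.5 equiv), CH2Cl2, 0 °C
Reagents that add atoms: tert-butyldimethylsilyl trifluoromethanesulfonate, CC(C)(C)[Si](C)(C)OS(=O)(=O)C(F)(F)F
Why: O-silylation with the silyl triflate and a hindered base is fast even next to the bromoalkene and touches no stereocentre.

Step 11
Reactants: 14 tert-butyl{[(1R,5S)-2-bromo-5-chloro-4,4-dimethylcyclohex-2-en-1-yl]oxy}dimethylsilane; 15 tributyl(vinyl)stannane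
Product: 16 tert-butyl{[(1R,5S)-5-chloro-2-ethenyl-4,4-dimethylcyclohex-2-en-1-yl]oxy}dimethylsilane
Conditions: 15 (1.3 equiv), Pd2(dba)3 (2.5 mol %), AsPh3 (10 mol %), DMF, 50 °C
Reagents that add atoms: tributyl(vinyl)stannane (15), C=C[Sn](CCCC)(CCCC)CCCC
Why: The Stille coupling is neutral, zerovalent palladium inserts only into the sp2 C–Br bond, and the alkyl chloride and the silyl ether are spectators.

Step 12
Reactants: 16 tert-butyl{[(1R,5S)-5-chloro-2-ethenyl-4,4-dimethylcyclohex-2-en-1-yl]oxy}dimethylsilane
Product: 17 (5R,7S,8aS)-5-(tert-butyldimethylsilyloxy)-7-chloro-8,8-dimethyl-3,5,6,7,8,8a-hexahydrobenzo[c][1,2]dioxine (C2–O trans to C4–OTBS and C6–Cl)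
Conditions: O2 (1 atm), tetraphenylporphyrin (1 mol %), white LED, CH2Cl2, −30 °C
Reagents that add atoms: dioxygen, O=O
Why: Energy transfer from photoexcited tetraphenylporphyrin turns ground-state O2 into singlet oxygen, which adds to the s-cis C2=C3–C7=C8 diene in a concerted suprafacial [4+2] cycloaddition, the reaction type long known for 1-vinylcycloalkenes and other semicyclic dienes. The 3,6-dihydro-1,2-dioxine ring is closed by cycloaddition, the C2–O and C8–O bonds forming in the same event, so the new C3=C7 alkene can only hold C2 and C8 cis. The one new stereocentre, C2, is controlled by the carbocycle: in the half-chair with C4–OTBS pseudoequatorial and C6–Cl equatorial, the pseudoaxial C1 methyl group lies on the same face as both heteroatoms and directly next to C2, so oxygen should approach from the opposite face, which shows only C4–H and C6–H. Periselectivity over the Schenck ene reaction is needed as well, and it is secured because C1 carries no hydrogen and the single allylic C4–H is geminal to the silyloxy group, a position from which singlet oxygen rarely abstracts. The pseudoequatorial silyl ether also clashes with C8 in the s-trans rotamer, which raises the share of the reactive s-cis form. Low temperature and an aprotic solvent should further favour cycloaddition and keep the peroxide intact.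

Step 13
Reactants: 17 endoperoxide
Product: 18 (1S,2E,3R,5S)-3-(tert-butyldimethylsilyloxy)-5-chloro-2-(2-hydroxyethylidene)-6,6-dimethylcyclohexan-1-ol (C8 cis to C2; E only because C4–OSi outranks C2–OH)
Conditions: thiourea (2.2 equiv), MeOH, 0 °C → rt
Reagents that add atoms: none
Why: Thiourea reduces the O–O bond of unsaturated endoperoxides chemoselectively by attack of sulfur on oxygen without breaking a C–O bond, so C2 and the cis placement of C2 and C8 on C3=C7 are carried over while alkene, silyl ether and alkyl chloride stay inert.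

Step 14
Reactants: 18 cis-enediol
Product: 19 (6R,8S,9aS)-6-(tert-butyldimethylsilyloxy)-8-chloro-2,2,9,9-tetramethyl-4,6,7,8,9,9a-hexahydro-2H-1,3-benzodioxepine
Conditions: Me2C(OMe)2 (5 equiv), PPTS (5 mol %), CH2Cl2, rt
Reagents that add atoms: 2,2-dimethoxypropane, COC(C)(C)OC
Why: Acid-catalysed transketalisation of a cis-2-ene-1,4-diol gives the seven-membered 4,7-dihydro-1,3-dioxepine acetonide, a known protecting mode that is open only because the two hydroxyl groups are held cis, and PPTS is too weak to cleave the TBS ether or ionise the allylic positions.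

Step 15
Reactants: 19 silylated acetonide
Product: 20 (6R,8S,9aS)-8-chloro-2,2,9,9-tetramethyl-4,6,7,8,9,9a-hexahydro-2H-1,3-benzodioxepin-6-ol
Conditions: Bu4NF (1.2 equiv), THF, 0 °C → rt
Reagents that add atoms: none
Why: Fluoride-induced desilylation is driven by the Si–F bond, and neither the ketal nor the equatorial C6 chloride is affected, since that chloride has no antiperiplanar hydrogen and lies on the same face as the C4 alkoxide.

Step 16
Reactants: 20 acetonide alcohol
Product: 21 (6S,8S,9aR)-6,8-dichloro-2,2,9,9-tetramethyl-4,6,7,8,9,9a-hexahydro-2H-1,3-benzodioxepine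
Conditions: PPh3 (1.5 equiv), Cl3CC(O)CCl3 (2 equiv), CH2Cl2, −20 → 0 °C
Reagents that add atoms: hexachloroacetone, O=C(C(Cl)(Cl)Cl)C(Cl)(Cl)Cl
Why: Appel-type chlorination with the PPh3–hexachloroacetone couple converts secondary allylic alcohols under neutral conditions into the unrearranged chlorides by SN2 attack of chloride on the oxyphosphonium ion, so C4 is inverted from R to S and C4–Cl ends trans to C6–Cl.

Step 17
Reactants: 21 dichloro acetonide
Product: 22 (1R,2E,3S,5S)-3,5-dichloro-2-(2-hydroxyethylidene)-6,6-dimethylcyclohexan-1-ol (C8 cis to C2)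
Conditions: AcOH–THF–H2O (3:1:1), rt
Reagents that add atoms: none
Why: Seven-membered acetonides hydrolyse readily in dilute aqueous acetic acid, conditions under which the allylic and alkyl chlorides do not solvolyse and no stereocentre is touched.

Step 18
Reactants: 22 dichloro cis-enediol
Product: 24 (1S,3S,4Z,5S)-3-bromo-4-(2-bromoethylidene)-1,5-dichloro-2,2-dimethylcyclohexane, via C8-bromo C2-alcohol 23 (not isolated)
Conditions: CBr4 (3 equiv), PPh3 (3 equiv), CH2Cl2, −20 → 0 °C
Reagents that add atoms: tetrabromomethane, BrC(Br)(Br)Br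
Why: In this double Appel bromination the primary allylic C8–OH reacts first and the C2 oxyphosphonium ion is then displaced from the rear by bromide, which inverts C2 from R to S, while the electron-withdrawing CH2Br group now on C7 and the C4 chloride hold back ionisation and attack at C7.

Compound list
1 | methyl 3,3-dimethylpent-4-enoate | COC(=O)CC(C)(C)C=C | starting material
2 | 3,3-dimethylpent-4-enal | O=CCC(C)(C)C=C | intermediate
3 | (2R)-2-chloro-3,3-dimethylpent-4-enal | O=C[C@H](Cl)C(C)(C)C=C | intermediate
4 | (2R)-2-chloro-3,3-dimethylpent-4-en-1-ol | OC[C@H](Cl)C(C)(C)C=C | intermediate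
5 | (2R)-2-chloro-3,3-dimethylpent-4-en-1-yl trifluoromethanesulfonate | O=S(=O)(OC[C@H](Cl)C(C)(C)C=C)C(F)(F)F | intermediate
6 | vinylmagnesium bromide | C=C[Mg]Br | starting material
7 | (4S)-4-chloro-3,3-dimethylhepta-1,6-diene | C=CC[C@H](Cl)C(C)(C)C=C | intermediate
8 | (4S)-4-chloro-3,3-dimethylcyclopent-1-ene | CC1(C)C=CC[C@@H]1Cl | intermediate
9 | bromoform | BrC(Br)Br | starting material
10 | (3S)-6,6-dibromo-3-chloro-2,2-dimethylbicyclo[3.1.0]hexane, CBr2 bridge anti to C–Cl | CC1(C)[C@@H]2[C@H](C[C@@H]1Cl)C2(Br)Br | intermediate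
11 | (5S)-2-bromo-5-chloro-4,4-dimethylcyclohex-2-en-1-ol, both carbinol epimers | CC1(C)C=C(Br)C(O)C[C@@H]1Cl | intermediate
12 | (5S)-2-bromo-5-chloro-4,4-dimethylcyclohex-2-en-1-one | CC1(C)C=C(Br)C(=O)C[C@@H]1Cl | intermediate
13 | (1R,5S)-2-bromo-5-chloro-4,4-dimethylcyclohex-2-en-1-ol | CC1(C)C=C(Br)[C@H](O)C[C@@H]1Cl | intermediate
14 | tert-butyl{[(1R,5S)-2-bromo-5-chloro-4,4-dimethylcyclohex-2-en-1-yl]oxy}dimethylsilane | CC1(C)C=C(Br)[C@H](O[Si](C)(C)C(C)(C)C)C[C@@H]1Cl | intermediate
15 | tributyl(vinyl)stannane | C=C[Sn](CCCC)(CCCC)CCCC | starting material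
16 | tert-butyl{[(1R,5S)-5-chloro-2-ethenyl-4,4-dimethylcyclohex-2-en-1-yl]oxy}dimethylsilane | CC1(C)C=C(C=C)[C@H](O[Si](C)(C)C(C)(C)C)C[C@@H]1Cl | intermediate
17 | (5R,7S,8aS)-5-(tert-butyldimethylsilyloxy)-7-chloro-8,8-dimethyl-3,5,6,7,8,8a-hexahydrobenzo[c][1,2]dioxine | CC1(C)[C@H]2OOCC=C2[C@H](O[Si](C)(C)C(C)(C)C)C[C@@H]1Cl | intermediate
18 | (1S,2E,3R,5S)-3-(tert-butyldimethylsilyloxy)-5-chloro-2-(2-hydroxyethylidene)-6,6-dimethylcyclohexan-1-ol | CC1(C)[C@@H](O)/C(=C\CO)[C@H](O[Si](C)(C)C(C)(C)C)C[C@@H]1Cl | intermediate
19 | (6R,8S,9aS)-6-(tert-butyldimethylsilyloxy)-8-chloro-2,2,9,9-tetramethyl-4,6,7,8,9,9a-hexahydro-2H-1,3-benzodioxepine | CC1(C)[C@H]2OC(C)(C)OCC=C2[C@H](O[Si](C)(C)C(C)(C)C)C[C@@H]1Cl | intermediate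
20 | (6R,8S,9aS)-8-chloro-2,2,9,9-tetramethyl-4,6,7,8,9,9a-hexahydro-2H-1,3-benzodioxepin-6-ol | CC1(C)[C@H]2OC(C)(C)OCC=C2[C@H](O)C[C@@H]1Cl | intermediate
21 | (6S,8S,9aR)-6,8-dichloro-2,2,9,9-tetramethyl-4,6,7,8,9,9a-hexahydro-2H-1,3-benzodioxepine | CC1(C)[C@H]2OC(C)(C)OCC=C2[C@@H](Cl)C[C@@H]1Cl | intermediate
22 | (1R,2E,3S,5S)-3,5-dichloro-2-(2-hydroxyethylidene)-6,6-dimethylcyclohexan-1-ol | CC1(C)[C@@H](O)/C(=C\CO)[C@@H](Cl)C[C@@H]1Cl | intermediate
23 | (1R,2E,3S,5S)-2-(2-bromoethylidene)-3,5-dichloro-6,6-dimethylcyclohexan-1-ol | CC1(C)[C@@H](O)/C(=C\CBr)[C@@H](Cl)C[C@@H]1Cl | intermediate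
24 | (1S,3S,4Z,5S)-3-bromo-4-(2-bromoethylidene)-1,5-dichloro-2,2-dimethylcyclohexane | CC1(C)[C@H](Br)/C(=C\CBr)[C@@H](Cl)C[C@@H]1Cl | target

Total step count: 18. Longest linear sequence: 18 steps (fully linear from 1).

Steps most likely to fail

Step 12. Oxygen may not distinguish the two diene faces well enough. Hydrogen abstraction from C4 (ene pathway) may compete with cycloaddition, or the diene may populate the s-cis rotamer too little. The fallback sets out from 16 and comes back at 18. A 1,4-diboration with B2pin2, catalysed by zerovalent platinum [Pt(dba)3, PCy3 or an enantiopure TADDOL-derived phosphonite, THF, 60 °C], also engages the s-cis diene. It places both boron atoms on one face and leaves C2 and C8 cis on C3=C7, which should give the C2,C8-bis(pinacolboronate) F1. Oxidation with H2O2/NaOH (THF, 0 °C) replaces each C–B bond by C–O with retention and leads to 18. No hydrogen abstraction is possible in this manifold, and a chiral ligand adds reagent control of the face to the substrate bias.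

Step 18. Bromide may attack C7 instead of the neopentyl-type C2 (allylic transposition). The C2 oxyphosphonium ion may ionise with erosion of configuration, or the C2 hydroxyl may close onto activated C8 (cyclodehydration). The fallback sets out from 22 and comes back at 24 by treating the two centres one after the other.
- Selective acylation of the primary alcohol (PivCl, pyridine, CH2Cl2, −20 °C) should give the C8 pivalate of the diol F2.
- C2 alone is then substituted with inversion under more forcing phosphine conditions (CBr4, P(n-Oct)3, toluene, 60 °C) to the C2 bromide C8 pivalate F3. No free hydroxyl is left to cyclise, and the bulky ester screens C7.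
- Reductive ester cleavage (i-Bu2AlH, CH2Cl2, −78 °C) frees the C2-bromo C8-alcohol F4.
- A simple primary Appel bromination (CBr4, PPh3, CH2Cl2, 0 °C) gives 24.

Step 4. The trivalent copper intermediate may expel the β-chloride, losing both heteroatoms with alkene formation. The reagent may also act as a base, or may attack sulfur and return the alcohol. The fallback sets out from 5 and comes back at 7 with a nucleophile that has no redox chemistry.
- Lithium (trimethylsilyl)acetylide (THF–DMPU, −78 → −20 °C) displaces the triflate to give the silylated enyne F5.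
- K2CO3/MeOH removes the silyl group to give the terminal enyne F6.
- Semihydrogenation (H2, Pd/CaCO3 poisoned with Pb(OAc)2, quinoline, hexane) stops at diene 7.

Further compounds
F1 | step 12 | C2,C8-bis(pinacolboronate) of the C4-silyloxy C6-chloro ethylidenecyclohexane, C2–B trans to C4–OTBS and C6–Cl, C8 cis to C2 | CC1(C)[C@@H](B2OC(C)(C)C(C)(C)O2)/C(=C\CB2OC(C)(C)C(C)(C)O2)[C@H](O[Si](C)(C)C(C)(C)C)C[C@@H]1Cl
F2 | step 18 | C8 pivalate of diol 22 | CC1(C)[C@@H](O)/C(=C\COC(=O)C(C)(C)C)[C@@H](Cl)C[C@@H]1Cl
F3 | step 18 | C2 bromide (inverted) C8 pivalate | CC1(C)[C@H](Br)/C(=C\COC(=O)C(C)(C)C)[C@@H](Cl)C[C@@H]1Cl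
F4 | step 18 | C2-bromo C8-alcohol | CC1(C)[C@H](Br)/C(=C\CO)[C@@H](Cl)C[C@@H]1Cl
F5 | step 4 | [(4S)-4-chloro-5,5-dimethylhept-6-en-1-yn-1-yl]trimethylsilane | C[Si](C)(C)C#CC[C@H](Cl)C(C)(C)C=C
F6 | step 4 | (4S)-4-chloro-3,3-dimethylhept-1-en-6-yne | C#CC[C@H](Cl)C(C)(C)C=C
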